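The numbers in the tables were computed on assumed constants, noise included.

Per minute and per equivalent of nucleophile: that is the unit in which I read the south-west, west and south runs, all with the electrophile at 0.20 M.

common to all: electrophile 0.20 M

| charge | nucleophile | remark | time |
|---|---|---|---|
| south-west | 1.3 equiv | run made earlier |  |
| west | 1.4 equiv | run made earlier |  |
| south | 2.3 equiv | run made earlier |  |
| autumn | 1.00 equiv |  | 5.0 min |
| dawn | 2.00 equiv |  | 5.0 min |

| run | time / min | electrophile / % | target / % |
|---|---|---|---|
| south-west | 0.200 | 98.7 | 2.1 |
| south-west | 0.417 | 95.8 | 3.9 |
| south-west | 0.667 | 93.8 | 5.8 |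
| south-west | 1.33 | 89.4 | 11.4 |
| south-west | 2.50 | 81.3 | 18.1 |
| west | 0.200 | 97.6 | 2.2 |
| west | 0.667 | 94.7 | 6.2 |
| west | 1.33 | 89.2 | 12.9 |
| west | 2.00 | 83.4 | 16.3 |
| west | 2.50 | 80.4 | 19.9 |
| south | 0.200 | 96.1 | 4.2 |
| south | 0.667 | 89.5 | 10.4 |
| south | 1.33 | 81.7 | 18.5 |
| south | 2.00 | 74.2 | 25.0 |
| south | 2.50 | 70.8 | 29.2 |

(each reading ± 0.5 percentage points)

- the earlier runs were read with a standard deviation of 0.5 percentage points
- a reading or a percentage of target counts all its forms, free or not

* part of the electrophile that has reacted at the end, autumn
* part of the electrophile that has reacted at the end, dawn
* what raising the equivalents of nucleophile from its lowest to its highest value here does to the part of the electrophile that has reacted (changes below 5 percentage points count as none) (it rises / it falls / no change)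

At 2.50 min, the logarithm of the electrophile's loss was 1.58 times as large in the south run as in the west run, with 1.64 times the equivalents, so I took the rate as first order in nucleophile.

I then solved two extreme versions. In the first, nucleophile is never spent (pseudo-first-order), and the last readings give a mean logarithmic loss per minute per equivalent charged of 0.0620 min⁻¹. In the second, the note that target counts free or not suggested that something holds it, so I let each reacted electrophile cost two nucleophile. The mean level over a run is then the charge less the part reacted, and the same readings give 0.0719 min⁻¹, a reading I call the spent-charge rate number: the electrophile's logarithmic loss per minute per equivalent of mean nucleophile at this concentration.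

That mean level needs the answer itself, so I put the never-spent answer in and went round once more.

| flask | never spent | second round |
|---|---|---|
| autumn | 26.7% | 23.2% |
| dawn | 46.2% | 42.5% |

I read the left column as the high side and committed to the right one, where dawn stands 19 percentage points above autumn, more than the 5 points that counts.

The forecast gave 24% for autumn, 42.5% for dawn and "it rises", noting that “This hints that product ties up nucleophile”.

Autumn gave 23.1% and dawn 41.1%: it rises by 18 points.

    electrophile + nucleophile → acid set free + target (k = 0.384 L mol⁻¹ min⁻¹)
    nucleophile + acid set free ⇌ protonated nucleophile, settled at all times (K = 12000 L mol⁻¹)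
    nucleophile + target ⇌ idle adduct, settled at all times (K = 4.37 L mol⁻¹)

In dawn, 2.46 equivalents of nucleophile were no longer free per electrophile reacted, against my two, and my second round stood 1.4 points above the result. I gave the same reckoning to the neighbour of dawn with the electrophile at 0.080 M, with equivalents and time held. I scaled the spent-charge rate number in proportion to the concentration, to 0.0288 min⁻¹; the never-spent round gave 22.0% and the second round 22.6%. That neighbour gave 23.0%, with 73% of its nucleophile still unbound.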